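The route rests on cutting the C7≡C8 triple bond next to the 3-hydroxy ring (ring A). Because C7 sits on the tetrasubstituted C5=C6 ring alkene and C8 on the methyl-bearing C9=C10 alkene, C7 can be carried as a ring-CH2 phenyl sulfone and C8 as the formyl carbon of a C30 polyenynal with every alkene already E. One pot then joins C7 to C8 and removes phosphate and sulfinate to leave the alkyne, with nothing stereochemical to control. The precursor pair is the (3R)-silyl-protected hydroxy-β-cyclogeranyl phenyl sulfone and the C30 aldehyde, itself made the same way from safranal and crocetin dialdehyde.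

Key step: step 11

Remarks on the chemistry:
- Carotenoid numbering is used for the C30 and C40 compounds: the hydroxylated ring A and its half of the chain are unprimed, the didehydro ring B and its half are primed.
- Compounds from 14 onward are assumed to be handled under argon with exclusion of light.
- Reactions run with lithium or potassium bases are assumed to be quenched with aqueous NH4Cl.

Step 1
Reactants: 1 ketoisophorone (2,6,6-trimethylcyclohex-2-ene-1,4-dione)
Product: 2 (6R)-2,2,6-trimethylcyclohexane-1,4-dione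
Conditions: ene-reductase OYE2, NADP+ (cat.), glucose dehydrogenase, D-glucose, phosphate buffer pH 6.5, 30 °C
Reagents that add atoms: none
Why: Flavin-dependent ene-reductase (old yellow enzyme) reduction of the enedione C=C bond, with NADPH recycled by glucose dehydrogenase, should add hydride and proton trans across C2=C3 inside the chiral active site and so set the methyl-bearing centre as R (asymmetric biocatalytic conjugate reduction), the run being stopped at full conversion to limit slow racemisation of this α-centre.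

Step 2
Reactants: 2 (6R)-2,2,6-trimethylcyclohexane-1,4-dione
Product: 3 (4R,6R)-4-hydroxy-2,2,6-trimethylcyclohexan-1-one (hydroxyl trans to the C6 methyl)
Conditions: LiBH(s-Bu)3, THF, −78 °C; then NaOH, H2O2, 0 °C
Reagents that add atoms: none
Why: In this substrate-controlled diastereoselective ketone reduction the bulky borohydride should leave the C1 carbonyl alone (flanked by CMe2 and CHMe) and attack the C4 carbonyl equatorially, away from the axial C2 methyl, giving the axial alcohol trans to the equatorial C6 methyl so that 4R is relayed from 6R, any cis epimer being removed by crystallisation or chromatography before C6 is erased.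

Step 3
Reactants: 3 (4R,6R)-4-hydroxy-2,2,6-trimethylcyclohexan-1-one
Product: 4 (4R,6R)-4-(tert-butyldimethylsilyloxy)-2,2,6-trimethylcyclohexan-1-one
Conditions: TBSCl, imidazole, DMF, rt
Reagents that add atoms: tert-butyldimethylsilyl chloride, CC(C)(C)[Si](C)(C)Cl
Why: Imidazole-promoted silyl ether formation on the secondary alcohol should give a protecting group that withstands the amide, organolithium, hydride and alkoxide reagents ahead and leaves with fluoride at the end.

Step 4
Reactants: 4 (4R,6R)-4-(tert-butyldimethylsilyloxy)-2,2,6-trimethylcyclohexan-1-one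
Product: 5 (4R)-4-(tert-butyldimethylsilyloxy)-2,6,6-trimethylcyclohex-1-en-1-yl trifluoromethanesulfonate
Conditions: LiN(i-Pr)2, THF, −78 °C; PhNTf2, −78 °C → rt
Reagents that add atoms: N-phenylbis(trifluoromethanesulfonimide), O=S(=O)(N(c1ccccc1)S(=O)(=O)C(F)(F)F)C(F)(F)F
Why: Only C6 carries an α-hydrogen (C2 is quaternary), so enolisation can give just one, tetrasubstituted enolate, which is O-sulfonylated (enol triflate formation), and the C6 centre is erased on purpose while C4 is untouched.

Step 5
Reactants: 5 (4R)-4-(tert-butyldimethylsilyloxy)-2,6,6-trimethylcyclohex-1-en-1-yl trifluoromethanesulfonate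
Product: 6 methyl (4R)-4-(tert-butyldimethylsilyloxy)-2,6,6-trimethylcyclohex-1-ene-1-carboxylate
Conditions: Pd(OAc)2, PPh3, CO (1 atm), MeOH, Et3N, DMF, 60 °C
Reagents that add atoms: carbon monoxide, [C-]#[O+]; methanol, CO
Why: Palladium-catalysed methoxycarbonylation of an enol triflate (oxidative addition to zerovalent palladium formed in situ, CO insertion, methanolysis of the acyl complex) is established for hindered cyclohexenyl triflates and installs C7 at the ester oxidation level.

Step 6
Reactants: 6 methyl (4R)-4-(tert-butyldimethylsilyloxy)-2,6,6-trimethylcyclohex-1-ene-1-carboxylate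
Product: 7 [(4R)-4-(tert-butyldimethylsilyloxy)-2,6,6-trimethylcyclohex-1-en-1-yl]methanol
Conditions: i-Bu2AlH, CH2Cl2, −78 → 0 °C
Reagents that add atoms: none
Why: Hydride reduction of the conjugated ester (1,2-reduction with a dialkylaluminium hydride) should give the primary allylic alcohol, the silyl ether and the tetrasubstituted alkene being inert.

Step 7
Reactants: 7 [(4R)-4-(tert-butyldimethylsilyloxy)-2,6,6-trimethylcyclohex-1-en-1-yl]methanol
Product: 9 (3R)-3-(tert-butyldimethylsilyloxy)-β-cyclogeranyl phenyl sulfone, via allylic bromide 8 (not isolated)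
Conditions: PPh3, CBr4, CH2Cl2, 0 °C; then PhSO2Na, DMF, rt
Reagents that add atoms: sodium benzenesulfinate, [Na+].[O-]S(=O)c1ccccc1
Why: Appel bromination turns the primary allylic alcohol into the bromide under neutral conditions that spare the silyl ether, and SN2 S-alkylation of the sulfinate in DMF should give the sulfone at the exocyclic carbon because the alternative SN2' site C5 is fully substituted.

Step 8
Reactants: 10 safranal (2,6,6-trimethylcyclohexa-1,3-diene-1-carbaldehyde)
Product: 11 safranol [(2,6,6-trimethylcyclohexa-1,3-dien-1-yl)methanol]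
Conditions: i-Bu2AlH, CH2Cl2, −78 °C
Reagents that add atoms: none
Why: Clean 1,2-reduction of the dienal carbonyl by the aluminium hydride (carbonyl reduction) should give the dienylic alcohol without touching the ring diene.

Step 9
Reactants: 11 safranol
Product: 13 safranyl phenyl sulfone, via dienylic bromide 12 (not isolated)
Conditions: PPh3, CBr4, CH2Cl2, −20 °C; then PhSO2Na, DMF, 0 °C → rt
Reagents that add atoms: sodium benzenesulfinate, [Na+].[O-]S(=O)c1ccccc1
Why: Appel bromination followed at once by SN2 S-alkylation of the sulfinate should give the sulfone at the primary carbon, the acid-free conditions and low temperature keeping the pentadienylic bromide from ionising and the homoannular diene intact.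

Step 10
Reactants: 13 safranyl phenyl sulfone; 14 crocetin dialdehyde
Product: 18 C30 aldehyde 3',4',7',8'-tetradehydro-8-apo-β-caroten-8-al, via lithium alkoxide adduct 15 (not isolated), via phosphate ester 16 (not isolated), via vinyl sulfone 17 (not isolated)
Conditions: 13, n-BuLi (1.0 equiv), THF, −78 °C; cannulated into 14 (3 equiv), THF, −78 °C; ClP(O)(OEt)2, −78 °C → rt; t-BuOK (4 equiv), −78 → 0 °C; aq. NH4Cl
Reagents that add atoms: none
Why: Julia-type addition of the α-lithiated allylic sulfone to one formyl group, phosphorylation of the alkoxide and tert-butoxide-induced double elimination (phosphate, then sulfinate with the C8' vinylic hydrogen) should give the C7'≡C8' enyne, with inverse addition into a threefold excess of the symmetrical dialdehyde holding the reaction to one end, lithium-bridged α-attack favoured over attack through the hindered C5', and the surplus dialdehyde recovered on chromatography.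

Step 11
Reactants: 9 (3R)-3-(tert-butyldimethylsilyloxy)-β-cyclogeranyl phenyl sulfone; 18 C30 aldehyde
Product: 22 (3R)-3-(tert-butyldimethylsilyloxy)-3',4',7,8,7',8'-hexadehydro-β,β-carotene, via lithium alkoxide adduct 19 (not isolated), via phosphate ester 20 (not isolated), via vinyl sulfone 21 (not isolated)
Conditions: 9 (1.3 equiv), n-BuLi (1.25 equiv), THF, −78 °C; 18 (1.0 equiv), −78 °C; ClP(O)(OEt)2 (1.5 equiv), −78 °C → rt; t-BuOK (5 equiv), −78 → 0 °C; aq. NH4Cl
Reagents that add atoms: none
Why: The C7 carbanion of lithiated 9 adds to the formyl carbon C8 of 18 to give the β-alkoxy sulfone, the alkoxide is phosphorylated in the flask, tert-butoxide removes the acidic C7 hydrogen to expel diethyl phosphate (E1cB) and form the C7=C8 vinyl sulfone, and a second equivalent removes the C8 vinylic hydrogen with loss of benzenesulfinate to leave C7≡C8. The closest known reaction type is the Julia-type addition of an allylic sulfone anion to an enal followed by one-pot double elimination to a conjugated enyne. No ring closes and no stereocentre is made: the transient centres at C7 and C8 and the vinyl sulfone geometry are erased, so their mixtures do not matter, and C3 with its silyl ether is remote and stable to the bases. The step needs α- and not γ-attack of the allylic anion, secured by the fully substituted γ-carbon C5 and lithium-bridged addition at −78 °C, and 1,2- and not conjugate addition, secured by the formyl carbon being the hardest and least hindered electrophilic site of the polyenynal. It also needs alkyne and not polyene formation: neither C6 nor C9 carries a hydrogen, so the vinyl sulfone cannot shift to an allyl sulfone and elimination across C7–C8 is the only activated exit, while the 9E alkene is never broken and keeps the geometry it has in 18. The sulfone is used in slight excess so that all of 18 is consumed before tert-butoxide is added and no free aldehyde meets the strong base.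

Step 12
Reactants: 22 (3R)-3-(tert-butyldimethylsilyloxy)-3',4',7,8,7',8'-hexadehydro-β,β-carotene
Product: 23 (3R)-3',4',7,8,7',8'-hexadehydro-β,β-caroten-3-ol (target, all-E)
Conditions: Bu4NF, THF, 0 °C → rt, dark
Reagents that add atoms: none
Why: Fluoride-induced cleavage of the secondary silyl ether (desilylation driven by Si–F bond formation) should free the C3 hydroxyl without touching the polyene, the two alkynes or the C3 configuration, since no bond to C3 is broken.

Compound list
1 | ketoisophorone (2,6,6-trimethylcyclohex-2-ene-1,4-dione) | CC1=CC(=O)CC(C)(C)C1=O | starting material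
2 | (6R)-2,2,6-trimethylcyclohexane-1,4-dione | C[C@@H]1CC(=O)CC(C)(C)C1=O | intermediate
3 | (4R,6R)-4-hydroxy-2,2,6-trimethylcyclohexan-1-one | C[C@@H]1C[C@@H](O)CC(C)(C)C1=O | intermediate
4 | (4R,6R)-4-(tert-butyldimethylsilyloxy)-2,2,6-trimethylcyclohexan-1-one | C[C@@H]1C[C@@H](O[Si](C)(C)C(C)(C)C)CC(C)(C)C1=O | intermediate
5 | (4R)-4-(tert-butyldimethylsilyloxy)-2,6,6-trimethylcyclohex-1-en-1-yl trifluoromethanesulfonate | O=S(=O)(OC1=C(C)C[C@@H](O[Si](C)(C)C(C)(C)C)CC1(C)C)C(F)(F)F | intermediate
6 | methyl (4R)-4-(tert-butyldimethylsilyloxy)-2,6,6-trimethylcyclohex-1-ene-1-carboxylate | COC(=O)C1=C(C)C[C@@H](O[Si](C)(C)C(C)(C)C)CC1(C)C | intermediate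
7 | [(4R)-4-(tert-butyldimethylsilyloxy)-2,6,6-trimethylcyclohex-1-en-1-yl]methanol | OCC1=C(C)C[C@@H](O[Si](C)(C)C(C)(C)C)CC1(C)C | intermediate
8 | (4R)-1-(bromomethyl)-4-(tert-butyldimethylsilyloxy)-2,6,6-trimethylcyclohex-1-ene | BrCC1=C(C)C[C@@H](O[Si](C)(C)C(C)(C)C)CC1(C)C | intermediate (not isolated)
9 | (3R)-3-(tert-butyldimethylsilyloxy)-β-cyclogeranyl phenyl sulfone [(4R)-4-(tert-butyldimethylsilyloxy)-2,6,6-trimethyl-1-(phenylsulfonylmethyl)cyclohex-1-ene] | O=S(=O)(CC1=C(C)C[C@@H](O[Si](C)(C)C(C)(C)C)CC1(C)C)c1ccccc1 | intermediate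
10 | safranal (2,6,6-trimethylcyclohexa-1,3-diene-1-carbaldehyde) | CC1=C(C=O)C(C)(C)CC=C1 | starting material
11 | safranol [(2,6,6-trimethylcyclohexa-1,3-dien-1-yl)methanol] | CC1=C(CO)C(C)(C)CC=C1 | intermediate
12 | 1-(bromomethyl)-2,6,6-trimethylcyclohexa-1,3-diene | CC1=C(CBr)C(C)(C)CC=C1 | intermediate (not isolated)
13 | safranyl phenyl sulfone [2,6,6-trimethyl-1-(phenylsulfonylmethyl)cyclohexa-1,3-diene] | CC1=C(CS(=O)(=O)c2ccccc2)C(C)(C)CC=C1 | intermediate
14 | crocetin dialdehyde [(2E,4E,6E,8E,10E,12E,14E)-2,6,11,15-tetramethylhexadeca-2,4,6,8,10,12,14-heptaenedial] | O=C/C(C)=C/C=C/C(C)=C/C=C/C=C(C)/C=C/C=C(\C)C=O | starting material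
15 | lithium alkoxide of the mono-adduct of 13 and 14: lithium salt of (all-E)-16-hydroxy-2,6,11,15-tetramethyl-17-(phenylsulfonyl)-17-(2,6,6-trimethylcyclohexa-1,3-dien-1-yl)heptadeca-2,4,6,8,10,12,14-heptaenal, both diastereomers at C16 and C17 | CC1=C(C(S(=O)(=O)c2ccccc2)C([O-])/C(C)=C/C=C/C(C)=C/C=C/C=C(C)/C=C/C=C(\C)C=O)C(C)(C)CC=C1.[Li+] | intermediate (not isolated)
16 | diethyl phosphate ester of the adduct (16-diethoxyphosphoryloxy analogue of 15, both diastereomers) | CC1=C(C(S(=O)(=O)c2ccccc2)C(OP(=O)(OCC)OCC)/C(C)=C/C=C/C(C)=C/C=C/C=C(C)/C=C/C=C(\C)C=O)C(C)(C)CC=C1 | intermediate (not isolated)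
17 | vinyl sulfone: (2E,4E,6E,8E,10E,12E,14E)-2,6,11,15-tetramethyl-17-(phenylsulfonyl)-17-(2,6,6-trimethylcyclohexa-1,3-dien-1-yl)heptadeca-2,4,6,8,10,12,14,16-octaenal, E/Z mixture at the sulfonyl-bearing alkene | CC1=C(C(S(=O)(=O)c2ccccc2)=C/C(C)=C/C=C/C(C)=C/C=C/C=C(C)/C=C/C=C(\C)C=O)C(C)(C)CC=C1 | intermediate (not isolated)
18 | C30 aldehyde, 3',4',7',8'-tetradehydro-8-apo-β-caroten-8-al [(2E,4E,6E,8E,10E,12E,14E)-2,6,11,15-tetramethyl-17-(2,6,6-trimethylcyclohexa-1,3-dien-1-yl)heptadeca-2,4,6,8,10,12,14-heptaen-16-ynal] | CC1=C(C#C/C(C)=C/C=C/C(C)=C/C=C/C=C(C)/C=C/C=C(\C)C=O)C(C)(C)CC=C1 | intermediate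
19 | lithium (3R)-3-(tert-butyldimethylsilyloxy)-7-(phenylsulfonyl)-3',4',7',8'-tetradehydro-7,8-dihydro-β,β-caroten-8-olate, both diastereomers at C7 and C8 | CC1=C(C#C/C(C)=C/C=C/C(C)=C/C=C/C=C(C)/C=C/C=C(\C)C([O-])C(S(=O)(=O)c2ccccc2)C3=C(C)C[C@@H](O[Si](C)(C)C(C)(C)C)CC3(C)C)C(C)(C)CC=C1.[Li+] | intermediate (not isolated)
20 | diethyl (3R)-3-(tert-butyldimethylsilyloxy)-7-(phenylsulfonyl)-3',4',7',8'-tetradehydro-7,8-dihydro-β,β-caroten-8-yl phosphate, both diastereomers at C7 and C8 | CC1=C(C#C/C(C)=C/C=C/C(C)=C/C=C/C=C(C)/C=C/C=C(\C)C(OP(=O)(OCC)OCC)C(S(=O)(=O)c2ccccc2)C3=C(C)C[C@@H](O[Si](C)(C)C(C)(C)C)CC3(C)C)C(C)(C)CC=C1 | intermediate (not isolated)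
21 | (3R)-3-(tert-butyldimethylsilyloxy)-7-(phenylsulfonyl)-3',4',7',8'-tetradehydro-β,β-carotene, E/Z mixture at C7=C8, all other alkenes E | CC1=C(C#C/C(C)=C/C=C/C(C)=C/C=C/C=C(C)/C=C/C=C(\C)C=C(S(=O)(=O)c2ccccc2)C3=C(C)C[C@@H](O[Si](C)(C)C(C)(C)C)CC3(C)C)C(C)(C)CC=C1 | intermediate (not isolated)
22 | (3R)-3-(tert-butyldimethylsilyloxy)-3',4',7,8,7',8'-hexadehydro-β,β-carotene (all-E) | CC1=C(C#C/C(C)=C/C=C/C(C)=C/C=C/C=C(C)/C=C/C=C(\C)C#CC2=C(C)C[C@@H](O[Si](C)(C)C(C)(C)C)CC2(C)C)C(C)(C)CC=C1 | intermediate
23 | (3R)-3',4',7,8,7',8'-hexadehydro-β,β-caroten-3-ol (all-E) | CC1=C(C#C/C(C)=C/C=C/C(C)=C/C=C/C=C(C)/C=C/C=C(\C)C#CC2=C(C)C[C@@H](O)CC2(C)C)C(C)(C)CC=C1 | target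

Total step count: 12
Longest linear sequence: 9 steps (steps 1–7, 11 and 12, from ketoisophorone). The safranal branch (steps 8–10) joins at step 11.

Steps most likely to fail

1. Step 11. The addition of the hindered C7 carbanion to the formyl group may revert before the alkoxide is phosphorylated. In the last elimination, removal of a ring C4 hydrogen may compete with removal of the C8 hydrogen and lead toward an allene-type product. The fallback sets out from 18, uses triflate 5 already in the route, and comes back at 22. Aldehyde 18 would be homologated by one carbon with lithiated trimethylsilyldiazomethane (Me3SiCHN2, LiN(i-Pr)2, THF, −78 °C → rt; Colvin rearrangement) to the terminal polyenyne F1. This would be coupled at once with enol triflate 5 (Pd(PPh3)4, CuI, i-Pr2NH, THF, rt; Sonogashira coupling), which forms the C6–C7 bond and gives 22 directly.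

2. Step 10. Addition may occur at both formyl groups. The free formyl groups of product and surplus dialdehyde may degrade under tert-butoxide, and the dialdehyde may dissolve poorly at low temperature. The fallback sets out from 14 and comes back at 18. Dialdehyde 14 would be acetalised with one equivalent of 2,2-dimethylpropane-1,3-diol (pyridinium p-toluenesulfonate, toluene, 4 Å sieves, 60 °C) to the mono-acetal F2, with bis-acetal and unreacted 14 separated and recycled. F2 would then be taken through the step 10 sequence with lithiated 13 in slight excess, passing through the lithium alkoxide adduct F3, the phosphate ester F4 and the vinyl sulfone F5 to the acetal-protected C30 enyne F6. Mild hydrolysis of F6 (aqueous oxalic acid, THF, rt) would give 18.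

3. Step 9. The pentadienylic bromide may ionise, rearrange or eliminate before it is displaced, and sulfinate may attack a ring carbon instead of the exocyclic carbon. The fallback sets out from 11 and comes back at 13. Alcohol 11 would be condensed with PhSSPh and Bu3P in THF (phosphine–disulfide redox condensation, no halide intermediate) to the allylic sulfide F7. Chemoselective sulfur oxidation of F7 (H2O2, catalytic (NH4)6Mo7O24, EtOH, 0 °C) would give sulfone 13.

Further compounds
F1 | step 11 | (3E,5E,7E,9E,11E,13E,15E)-3,7,12,16-tetramethyl-18-(2,6,6-trimethylcyclohexa-1,3-dien-1-yl)octadeca-3,5,7,9,11,13,15-heptaene-1,17-diyne | CC1=C(C#C/C(C)=C/C=C/C(C)=C/C=C/C=C(C)/C=C/C=C(\C)C#C)C(C)(C)CC=C1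
F2 | step 10 | crocetin dialdehyde mono-acetal, (2E,4E,6E,8E,10E,12E,14E)-15-(5,5-dimethyl-1,3-dioxan-2-yl)-2,6,11-trimethylhexadeca-2,4,6,8,10,12,14-heptaenal | O=C/C(C)=C/C=C/C(C)=C/C=C/C=C(C)/C=C/C=C(\C)C1OCC(C)(C)CO1
F3 | step 10 | lithium alkoxide adduct of lithiated 13 and F2 (both diastereomers at the two new sp3 carbons) | CC1=C(C(S(=O)(=O)c2ccccc2)C([O-])/C(C)=C/C=C/C(C)=C/C=C/C=C(C)/C=C/C=C(\C)C3OCC(C)(C)CO3)C(C)(C)CC=C1.[Li+]
F4 | step 10 | diethyl phosphate ester of the adduct F3 (both diastereomers) | CC1=C(C(S(=O)(=O)c2ccccc2)C(OP(=O)(OCC)OCC)/C(C)=C/C=C/C(C)=C/C=C/C=C(C)/C=C/C=C(\C)C3OCC(C)(C)CO3)C(C)(C)CC=C1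
F5 | step 10 | vinyl sulfone of the acetal series (E/Z mixture at the sulfonyl-bearing alkene, all other alkenes E) | CC1=C(C(S(=O)(=O)c2ccccc2)=C/C(C)=C/C=C/C(C)=C/C=C/C=C(C)/C=C/C=C(\C)C3OCC(C)(C)CO3)C(C)(C)CC=C1
F6 | step 10 | 5,5-dimethyl-1,3-dioxan-2-yl acetal of the C30 aldehyde 18 (all-E) | CC1=C(C#C/C(C)=C/C=C/C(C)=C/C=C/C=C(C)/C=C/C=C(\C)C2OCC(C)(C)CO2)C(C)(C)CC=C1
F7 | step 9 | phenyl (2,6,6-trimethylcyclohexa-1,3-dien-1-yl)methyl sulfide | CC1=C(CSc2ccccc2)C(C)(C)CC=C1
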